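(The numbers are invented; no experiment stands behind them.)

Time is the axis here: we draw spent catalyst against it, from the first seconds to the level where the curve ends.

substrate 5.0 mM; salt in the second phase 6.00 mM; spent carrier 0.50 mM; volume of the second phase over the first 0.50

    substrate + spent carrier → spent catalyst (k1 = 8.79 M⁻¹ s⁻¹)
    spent carrier + salt in the second phase ⇌ fresh carrier + spent salt in the second phase (K2 = 17, k2 = 43.1 M⁻¹ s⁻¹)
    substrate + fresh carrier → target + spent carrier (k3 = 37.6 M⁻¹ s⁻¹)

- in the second phase: salt in the second phase, spent salt in the second phase; everything else is in the first
- charges count per volume of the first phase; a concentration in a rate is the amount of a species over the volume of its own phase; every rate counts per litre of the first phase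
- charge of substrate (flask): 5.0 mM

- the form that holds most of the catalyst when 30% of the substrate are converted (spent catalyst / spent carrier / fresh carrier)
- its share of the catalyst then
- apparent order in salt in the second phase when 30% of the substrate are converted (percent change of the rate of making target for one percent more salt in the second phase charged)

The salt sits in the smaller phase, so its own concentration is 12.0 mM. All the catalyst starts as spent carrier, and the salt turns it into fresh carrier at 31 min⁻¹, faster than substrate turns it into spent catalyst at 2.6 min⁻¹. Spent catalyst starts with a slope of 1.32 mM min⁻¹, but the knee comes after about 1.42 s, when fresh and spent carrier have reached their balance. We reckon that the knee leaves an offset of 0.0229 mM of spent catalyst.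

Past the knee, we take the salt to remake fresh carrier as fast as substrate uses it up. Fresh over spent carrier is then S, the rate constant of the salt's step times [salt] in its own phase, over the rate constant of the target's step times [substrate], and we hold S at its starting value, 2.75. Each substrate consumed makes either target or spent catalyst, and both rates carry [substrate], which cancels in their ratio. The rate integrates in closed form: spent catalyst grows in a straight line with substrate consumed, with slope f = 0.0783, which is the rate constant of the loss over the sum of that constant and S times the target's constant, the leak per substrate consumed.

At the conversion asked, spent catalyst is then 28.1% of the catalyst. Fresh carrier, the resting state of the working round, holds 52.8%. The curve ends at 82.9% if the whole charge of substrate is counted as consumed. One percent more salt raises S by one percent, which gives an order of 0.568 from the split and the smaller loss together. We take that as a low figure, since salt is consumed along the way and one percent on the charge is more than one percent on what then stands.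

The forecast says fresh carrier at 53% with order 0.7, holding among its grounds that “more salt means less catalyst lost by that point”.

The flask gives fresh carrier at 52.9% and order 0.69, with spent catalyst at 28.6%, and our order of 0.568 lies lower. Between 1.00 min and 2.00 min spent catalyst rose by 0.0689 mM while substrate fell by 0.968 mM, a reading of 0.0712 per substrate beside f of 0.0783. At 20.0 min, with 0.289% of the substrate left, spent catalyst stands below our end level, at 75.6% of the catalyst.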